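How much G stands in the noon flask at 4.0 h, and which change adds most?

| flask | Z | D | remark | time | volume of the second phase over the first |
|---|---|---|---|---|---|
| noon | 0.10 M | 0.80 equiv | the very flask that is asked about, followed so far |  |  |
| dusk | 0.20 M | 0.80 equiv | run made earlier |  |  |
| flask | 0.10 M | 0.800 equiv |  | 4.0 h | 1.0 |

| noon: time / min | noon: G / % | dusk: time / h | dusk: G / % |
|---|---|---|---|
| 10.0 | 1.3 | 0.250 | 5.1 |
| 15.0 | 2.9 | 0.833 | 24.4 |
| 25.0 | 7.1 | 1.33 | 36.1 |
| 40.0 | 12.2 | 2.00 | 48.4 |
| 80.0 | 26.9 | 3.00 | 59.9 |
| 120 | 39.0 | 4.00 | 66.4 |

(each reading ± 0.5 percentage points)

* amount of G at 4.0 h, in percent of the Z charged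
* the change that raises the amount of G at 4.0 h, in percent of the Z charged most ("none" if none brings more than 2 percentage points) (south / south-west / none)
* amount of G at 4.0 h, in percent of the Z charged, after south

- south: doubling the transfer coefficient of D, all else as stated
- south-west: doubling the amount of D, all else as stated

- in the second phase: D; everything else is in the first
- charges count per volume of the first phase; a concentration in a rate is the amount of a species over the volume of its own phase; every rate counts per litre of the first phase
- the numbers in the tables scatter with a standard deviation of 0.5 percentage points
- reactions considered so far: L <-> D; Z + L -> G; L <-> J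
- the earlier runs hold the two phases in the same ratio of volumes as the flask asked about

Write the balance of D, the limiting reagent at 0.800 equiv. Each G takes one L and each L comes from D, while J merely holds L back, so G in the noon flask has a ceiling of that many equivalents. So count the open share, the part of the ceiling not yet turned into G: 0.512 at 120 min. Now assume that equal times cut this share by equal factors. Then 4.0 h squares it to 0.263, which gives 59.0% G. But that assumption needs a test, so take dusk's 2.00 h reading: squaring its open share gives 67.5% at 4.00 h, against 66.4% read. South leaves the ceiling in place, whereas south-west doubles D to 1.60 equiv, more than the one equivalent of Z charged, so Z becomes the limiting reagent and the ceiling becomes the Z charged.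

The forecast gives 59%, 67% after south, and south-west as best, on the grounds that “the driving force stays large”.

The flask gives 58.9%, and 64.2% after south. Best is south-west, adding 32 percentage points against 5.4 points for south.

    L ⇌ D, rate k1*([L] - [D]/K1) per volume of the first phase (partition coefficient = 0.840, kL = 1.80 × 10⁻⁴ s⁻¹)
    Z + L → G (k = 0.00750 L mol⁻¹ s⁻¹)
    L ⇌ J (K = 0.920, k = 6.20 × 10⁻⁴ s⁻¹)

At 4.00 h the open share stands at 0.264, held as D at 11.9% of its charge, c(L) 0.00574 M and c(J) 0.00585 M.

Read the same flask at 1.0 h: the root of the open share is 0.716, giving 22.7% G. The computed result is 20.6%.

Readings and results are calculated from invented constants; noise was put on by code.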